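**Plan**

Briarane numbering is used: C1 (quaternary, Me C15) and C10 are the fusion carbons, ring A is C1/C10–C14 (Me C20 on C11), the ten-membered ring is C1–C10 (C16 on C5), the lactone is C7–O–C19–C17–C8, and β is the face of C15. C7 is both the allylic carbinol carbon beside C5=C6 and the alkoxy carbon of the γ-lactone, its oxygen lying four atoms from C19, so a C6 alkenyl metal adding to a C7 aldehyde forms the last ring bond and frees the alkoxide that acylates on a C19 ester.
Retrosynthetic cuts, in order: C6–C7 together with O7–C19 (one flask); the C4 ester; C3–C4 (boron aldol); C8–C9 (alkenylchromium addition) and the C7/C8 oxygens (osmylation); C9–C10 ([2,3]-Wittig shift); C1–C2 and C1–C15 (enolate reactions of carvone).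
Forward: ring A from (S)-carvone; then the C7–C9/C17–C19 arm from an enol triflate made from the (S)-Roche ester; then the C3–C6/C16 arm from a silyl enal made from propargyl alcohol; then the ten-membered ring and the lactone close together, followed by three finishing steps.
Stereochemistry: C14 from carvone (Criegee, retention); C1 by methylation anti to isopropenyl; C10 by suprafacial [2,3] shift from the 12β oxygen (trans epoxidation, Wharton); C9 by Felkin–Anh addition; C8 by osmylation anti to C9–OH; C17 from the Roche ester; C4 from (−)-Ipc2BCl; C2 by 1,3-anti reduction; C7 in the key step; the side-chain centre from (R)-3-hydroxybutanoic acid; 5Z from syn silylstannation.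

Key step: step 34

Assumption: (−)-Ipc2BCl is taken as the reagent enantiomer whose enol borinate adds to the Re face of the enal (4R); if a trial aldol shows the opposite sense, (+)-Ipc2BCl is used with no other change.

**Enol triflate 5 (C7, C8, C17–C19)**

Step 1
Reactants: 1 methyl (S)-3-hydroxy-2-methylpropanoate
Product: 2 methyl (S)-2-methyl-3-(triethylsilyloxy)propanoate
Conditions: Et3SiCl, imidazole, CH2Cl2, 0 → 25 °C
Reagents that add atoms: chlorotriethylsilane, CC[Si](Cl)(CC)CC
Why: Silyl ether formation protects the future C19 hydroxyl through the organometallic steps and leaves the C17 centre untouched.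

Step 2
Reactants: 2 methyl (S)-2-methyl-3-(triethylsilyloxy)propanoate
Product: 3 (S)-N-methoxy-N,2-dimethyl-3-(triethylsilyloxy)propanamide
Conditions: MeNH(OMe)·HCl, i-PrMgCl, THF, −20 → 0 °C
Reagents that add atoms: N,O-dimethylhydroxylamine hydrochloride, Cl.CNOC
Why: Aminolysis of the ester by the magnesium amide (Weinreb amide formation) is fast at low temperature and should not enolise the α-centre.

Step 3
Reactants: 3 (S)-N-methoxy-N,2-dimethyl-3-(triethylsilyloxy)propanamide
Product: 4 (S)-3-methyl-4-(triethylsilyloxy)butan-2-one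
Conditions: MeMgBr, THF, 0 °C; aq. NH4Cl
Reagents that add atoms: methylmagnesium bromide, C[Mg]Br
Why: In the Weinreb ketone synthesis the chelated adduct stops at the methyl ketone, whose carbonyl carbon becomes C8 and whose methyl becomes C7.

Step 4
Reactants: 4 (S)-3-methyl-4-(triethylsilyloxy)butan-2-one
Product: 5 (S)-3-methyl-4-(triethylsilyloxy)but-1-en-2-yl trifluoromethanesulfonate
Conditions: KN(SiMe3)2, THF, −78 °C; PhNTf2, −78 → 0 °C
Reagents that add atoms: N-phenylbis(trifluoromethanesulfonimide), O=S(=O)(N(c1ccccc1)S(=O)(=O)C(F)(F)F)C(F)(F)F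
Why: Kinetic deprotonation by the bulky amide takes place at the methyl group, away from the C17 centre, and O-sulfonylation of that enolate gives the enol triflate.

**Silyl enal 9 (C4–C6, C16)**

Step 5
Reactants: 6 prop-2-yn-1-ol
Product: 7 tert-butyldiphenyl(prop-2-yn-1-yloxy)silane
Conditions: t-BuPh2SiCl, imidazole, CH2Cl2, 25 °C
Reagents that add atoms: tert-butyl(chloro)diphenylsilane, CC(C)(C)[Si](Cl)(c1ccccc1)c1ccccc1
Why: Silyl ether formation with a group robust to acid, base and mild fluoride, chosen to stay on C16–O until the last step.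

Step 6
Reactants: 7 tert-butyldiphenyl(prop-2-yn-1-yloxy)silane
Product: 8 (Z)-tert-butyldiphenyl{[2-(tributylstannyl)-3-(trimethylsilyl)prop-2-en-1-yl]oxy}silane
Conditions: Me3SiSnBu3, Pd(PPh3)4 (cat.), THF, 65 °C
Reagents that add atoms: trimethyl(tributylstannyl)silane, CCCC[Sn](CCCC)(CCCC)[Si](C)(C)C
Why: Pd-catalysed silylstannation of a terminal alkyne is a syn addition that places tin on the internal carbon (C5) and silicon on the terminal carbon (C6), which fixes the later C5=C6 geometry.

Step 7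
Reactants: 8 (Z)-tert-butyldiphenyl{[2-(tributylstannyl)-3-(trimethylsilyl)prop-2-en-1-yl]oxy}silane
Product: 9 (Z)-2-[(tert-butyldiphenylsilyloxy)methyl]-3-(trimethylsilyl)prop-2-enal
Conditions: n-BuLi, THF, −78 °C; HCONMe2, −78 → 0 °C; H2O
Reagents that add atoms: N,N-dimethylformamide, CN(C)C=O
Why: Tin–lithium exchange proceeds with retention of olefin geometry and the alkenyllithium is formylated, so silicon ends cis to the new C4 aldehyde.

**Side-chain acid 11**

Step 8
Reactants: 10 (R)-3-hydroxybutanoic acid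
Product: 11 (R)-3-acetoxybutanoic acid
Conditions: AcCl, CH2Cl2, 0 → 25 °C; H2O
Reagents that add atoms: acetyl chloride, CC(Cl)=O
Why: O-Acetylation of the secondary alcohol does not touch the stereocentre, and any mixed anhydride is hydrolysed on work-up.

**Ring A and the C9 aldehyde**

Step 9
Reactants: 12 (S)-carvone; 13 acetaldehyde
Product: 14 trans-6-(1-hydroxyethyl)carvone (carbinol epimers)
Conditions: LiN(i-Pr)2, THF, −78 °C; 13, −78 °C; H2O
Reagents that add atoms: none
Why: Kinetic α′-deprotonation of carvone and aldol addition anti to the isopropenyl group install C2 and C3; the configurations formed at C1 and C2 do not matter, because C1 is re-enolised in step 11 and C2 is oxidised in step 24.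

Step 10
Reactants: 14 trans-6-(1-hydroxyethyl)carvone
Product: 15 triethylsilyl ether of 14
Conditions: Et3SiCl, imidazole, 4-(dimethylamino)pyridine (cat.), CH2Cl2, 0 → 25 °C
Reagents that add atoms: chlorotriethylsilane, CC[Si](Cl)(CC)CC
Why: Silyl ether formation masks the C2 oxygen as a poor leaving group before the second enolisation.

Step 11
Reactants: 15 triethylsilyl ether of 14
Product: 16 quaternary enone (C1 methyl trans to isopropenyl)
Conditions: LiN(i-Pr)2, THF/DMPU, −78 °C; MeI, −78 → −30 °C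
Reagents that add atoms: iodomethane, CI
Why: In this enolate alkylation the tetrasubstituted enolate should take up MeI on the face anti to the neighbouring isopropenyl group, which sets quaternary C1 with C15 trans and the C2 arm cis to the C14 substituent; β-elimination of the silyloxy group is expected to be slow at low temperature.

Step 12
Reactants: 16 quaternary enone
Product: 17 11,12β-epoxy ketone
Conditions: 30% H2O2, NaOH (0.3 equiv), MeOH, 0 °C
Reagents that add atoms: hydrogen peroxide, OO
Why: Nucleophilic (Weitz–Scheffer) epoxidation attacks only the enone, and hydroperoxide adds to C12 trans to the C14 substituent as in other 5-substituted cyclohexenones, giving the β-epoxide.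

Step 13
Reactants: 17 11,12β-epoxy ketone
Product: 19 epoxy ketone C14 acetate, via methoxy hydroperoxide 18 (not isolated)
Conditions: O3, CH2Cl2/MeOH (5:1), −78 °C; then Ac2O, Et3N, 4-(dimethylamino)pyridine (cat.), −78 → 40 °C
Reagents that add atoms: ozone, [O-][O+]=O; methanol, CO
Why: Ozonolysis in methanol and acetylation of the resulting methoxy hydroperoxide trigger the Criegee rearrangement, in which C14 migrates to oxygen with retention, so the isopropenyl group becomes the 14α-acetate; the epoxy ketone carries no other olefin.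

Step 14
Reactants: 19 epoxy ketone C14 acetate
Product: 20 ring A allylic alcohol (12β-OH, C10=C11)
Conditions: N2H4·H2O (3 equiv), AcOH (0.5 equiv), MeOH, 0 → 25 °C
Reagents that add atoms: none
Why: In the Wharton transposition the epoxy hydrazone fragments with loss of N2, which moves the double bond to C10=C11 and keeps the C12–O bond of the epoxide; the hindered acetate should survive the short exposure to hydrazine.

Step 15
Reactants: 20 ring A allylic alcohol
Product: 21 O12 tributylstannylmethyl ether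
Conditions: KH, 18-crown-6 (cat.), Bu3SnCH2I, THF, 0 °C
Reagents that add atoms: tributyl(iodomethyl)stannane, CCCC[Sn](CI)(CCCC)CCCC
Why: Williamson etherification of the potassium alkoxide; the acetate, trans-1,3 to the alkoxide on the ring, cannot migrate to it.

Step 16
Reactants: 21 O12 tributylstannylmethyl ether
Product: 22 ring A diol (10β-CH2OH, 14α-OH)
Conditions: n-BuLi (4 equiv), THF, −78 °C; H2O
Reagents that add atoms: none
Why: Tin–lithium exchange gives the α-alkoxymethyllithium, whose [2,3]-Wittig (Still–Wittig) shift carries the carbon suprafacially from O12 to the β face of C10, setting C10 and the C11=C12 olefin; the excess n-BuLi consumes the C14 acetate, which is restored in step 22.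

Step 17
Reactants: 22 ring A diol
Product: 23 ring A hydroxy aldehyde (C9 aldehyde)
Conditions: 2,2,6,6-tetramethylpiperidin-1-oxyl (cat.), PhI(OAc)2, CH2Cl2, 25 °C
Reagents that add atoms: none
Why: The oxoammonium oxidation is selective for the primary alcohol over the hindered secondary C14–OH and is mild enough to leave the α-centre and the β,γ-olefin in place.

**South arm (C7–C9, C17–C19)**

Step 18
Reactants: 23 ring A hydroxy aldehyde; 5 (S)-3-methyl-4-(triethylsilyloxy)but-1-en-2-yl trifluoromethanesulfonate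
Product: 24 (9R) allylic alcohol
Conditions: 5 (2 equiv), CrCl2 (5 equiv), NiCl2 (0.05 equiv), DMF, 25 °C
Reagents that add atoms: none
Why: Intermolecular Nozaki–Hiyama–Kishi coupling: the alkenylchromium from the triflate adds to the aldehyde under Felkin–Anh control with quaternary C1 anti to the nucleophile, which should give the 9R carbinol; the free C14 hydroxyl is tolerated.

Step 19
Reactants: 24 (9R) allylic alcohol
Product: 25 tetraol (C7, C8, C9, C14 hydroxyls)
Conditions: OsO4 (0.03 equiv), N-methylmorpholine N-oxide, acetone/H2O (8:1), 0 → 25 °C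
Reagents that add atoms: N-methylmorpholine N-oxide, C[N+]1([O-])CCOCC1; water, O
Why: Upjohn dihydroxylation: OsO4 should add to the 1,1-disubstituted olefin anti to the allylic C9 hydroxyl in the conformer with C9–H in the olefin plane, giving the erythro C8/C9 relationship of the target, while the trisubstituted ring olefin is shielded by C10 and C1.

Step 20
Reactants: 25 tetraol
Product: 26 C7 tert-butyldimethylsilyl ether
Conditions: t-BuMe2SiCl, imidazole, DMF, 0 °C
Reagents that add atoms: tert-butyl(chloro)dimethylsilane, CC(C)(C)[Si](C)(C)Cl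
Why: Silylation selects the only primary hydroxyl, so that the C8/C9 diol alone is left able to form a five-membered acetal.

Step 21
Reactants: 26 C7 tert-butyldimethylsilyl ether
Product: 27 C8/C9 acetonide
Conditions: 2,2-dimethoxypropane, pyridinium p-toluenesulfonate (cat.), CH2Cl2, 25 °C
Reagents that add atoms: 2,2-dimethoxypropane, COC(C)(C)OC
Why: Acid-catalysed transacetalisation closes the dioxolane on the vicinal C8/C9 diol; the isolated C14 hydroxyl cannot form a cyclic acetal.

Step 22
Reactants: 27 C8/C9 acetonide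
Product: 28 C14 acetate
Conditions: Ac2O, pyridine, 4-(dimethylamino)pyridine (cat.), CH2Cl2, 25 °C
Reagents that add atoms: acetic anhydride, CC(=O)OC(C)=O
Why: Nucleophile-catalysed acetylation of the one free hydroxyl puts the final acetate on C14.

Step 23
Reactants: 28 C14 acetate
Product: 29 C2,C19 diol
Conditions: HF·pyridine, pyridine, THF, 0 → 25 °C
Reagents that add atoms: none
Why: Buffered fluoride cleaves the two triethylsilyl ethers far faster than the neopentylic primary tert-butyldimethylsilyl ether, and the acetonide and acetate are stable to it.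

Step 24
Reactants: 29 C2,C19 diol
Product: 30 keto aldehyde (C2 methyl ketone, C19 aldehyde)
Conditions: Dess–Martin periodinane, NaHCO3, CH2Cl2, 0 → 25 °C
Reagents that add atoms: none
Why: The buffered hypervalent-iodine oxidation converts both alcohols in one operation and should not epimerise C17.

Step 25
Reactants: 30 keto aldehyde
Product: 31 keto acid
Conditions: NaClO2, NaH2PO4, 2-methylbut-2-ene, t-BuOH/H2O, 0 °C
Reagents that add atoms: sodium chlorite, [Na+].[O-]Cl=O
Why: Pinnick oxidation takes only the aldehyde to the acid, and the scavenger protects the ring olefin from hypochlorite.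

Step 26
Reactants: 31 keto acid
Product: 32 keto ester (C2 methyl ketone, C19 methyl ester)
Conditions: Me3SiCHN2, PhMe/MeOH (4:1), 0 °C
Reagents that add atoms: (trimethylsilyl)diazomethane, C[Si](C)(C)C=[N+]=[N-]
Why: Methylation of the carboxylic acid by the diazoalkane is fast and neutral, so C17 and the ketone are not affected.

**North arm (C3–C6, C16) and the precursor**

Step 27
Reactants: 32 keto ester; 9 (Z)-2-[(tert-butyldiphenylsilyloxy)methyl]-3-(trimethylsilyl)prop-2-enal
Product: 33 (4R) aldol adduct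
Conditions: (−)-Ipc2BCl, Et3N, Et2O, −78 → 0 °C; 9, −78 → −20 °C; H2O2, pH 7 buffer, MeOH, 0 °C
Reagents that add atoms: none
Why: Boron aldol reaction: the methyl ketone is enolised at C3, the only enolisable position under these conditions, and the enol borinate adds to the enal through a cyclic transition state on the aldehyde face selected by the isopinocampheyl ligands, which should give the 4R carbinol.

Step 28
Reactants: 33 (4R) aldol adduct
Product: 34 (2R,4R) anti diol
Conditions: Me4NBH(OAc)3, MeCN/AcOH (1:1), −30 °C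
Reagents that add atoms: none
Why: Evans–Saksena reduction: the C4 hydroxyl binds the triacetoxyborohydride and delivers hydride to the C2 ketone through a chair transition state, giving the 1,3-anti diol.

Step 29
Reactants: 34 (2R,4R) anti diol; 11 (R)-3-acetoxybutanoic acid
Product: 35 C4 (R)-3-acetoxybutanoate
Conditions: 11, N,N′-dicyclohexylcarbodiimide, 4-(dimethylamino)pyridine (0.1 equiv), CH2Cl2, −20 → 0 °C
Reagents that add atoms: none
Why: Steglich esterification should select the allylic C4 hydroxyl, because the C2 hydroxyl is neopentylic beside quaternary C1; low temperature and little base avoid β-elimination of the acetoxy acid.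

Step 30
Reactants: 35 C4 (R)-3-acetoxybutanoate
Product: 36 C2 acetate
Conditions: Ac2O, pyridine, 4-(dimethylamino)pyridine, CH2Cl2, 25 °C
Reagents that add atoms: acetic anhydride, CC(=O)OC(C)=O
Why: Nucleophile-catalysed acetylation with excess anhydride acylates the remaining hindered secondary hydroxyl.

Step 31
Reactants: 36 C2 acetate
Product: 37 (5Z) C6 iodoalkene
Conditions: N-iodosuccinimide, (CF3)2CHOH, 0 °C
Reagents that add atoms: N-iodosuccinimide, O=C1CCC(=O)N1I
Why: Iododesilylation: iodonium attacks the silicon-bearing carbon and the β-silyl cation loses silicon, an ipso substitution with retention in the ionising solvent that gives the Z-iodoalkene; no free hydroxyl is present to trap an iodonium ion on the ring olefin.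

Step 32
Reactants: 37 (5Z) C6 iodoalkene
Product: 38 C7 primary alcohol
Conditions: HF·pyridine, pyridine, THF, 0 → 25 °C
Reagents that add atoms: none
Why: Buffered fluoride removes the primary tert-butyldimethylsilyl ether and leaves the far more stable tert-butyldiphenylsilyl ether, the acetonide and the esters.

Step 33
Reactants: 38 C7 primary alcohol
Product: 39 (5Z)-iodoalkene C7 aldehyde
Conditions: Dess–Martin periodinane, NaHCO3, CH2Cl2, 25 °C
Reagents that add atoms: none
Why: Hypervalent-iodine oxidation of the neopentylic primary alcohol gives an aldehyde that has no α-hydrogen and so cannot epimerise or enolise.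

**Key step and completion**

Step 34
Reactants: 39 (5Z)-iodoalkene C7 aldehyde
Product: 41 tetracyclic (7S) γ-lactone, via C7 hydroxy ester 40 (not isolated)
Conditions: CrCl2 (15 equiv), NiCl2 (0.15 equiv), degassed DMSO/THF (3:1), 0.002 M, 25 °C, then 40 °C; aq. NH4Cl
Reagents that add atoms: none
Why: Divalent chromium reduces NiCl2 to zerovalent nickel, which inserts into the C6–I bond with retention of the Z geometry and hands the alkenyl group to trivalent chromium; the alkenylchromium adds to the C7 aldehyde, the only carbonyl it attacks beside six ester groups. The closest known reaction type is the Nozaki–Hiyama–Kishi macrocyclisation of iodoalkene aldehydes, followed by the acylation of a γ-alkoxide on an ester that is familiar from chromium-mediated butyrolactone syntheses. The ten-membered carbocycle closes by a 10-exo-trig carbonyl addition (C6 to C7) and the γ-lactone by a 5-exo-trig acyl substitution of the C7 chromium alkoxide on the C19 methyl ester with loss of methoxide. The one new stereocentre, C7, is set in the macrocyclic transition state: the acetonide ties C8 and C9 into a ring and leaves one face of the C7 carbonyl open, and the C2–C6 arm, held equatorial on ring A, should reach that face so that C6 ends trans to C9 across the lactone (7S). The step needs ring closure to win over intermolecular coupling, which high dilution and the turn imposed by quaternary C1, the Z olefin and the acetonide should secure, and it needs the alkoxide to acylate on C19 and not on a neighbouring ester, which the five-membered geometry (the ester sits on C8, next to C7) secures.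

Step 35
Reactants: 41 tetracyclic (7S) γ-lactone
Product: 42 C8,C9 diol
Conditions: CF3CO2H/H2O (9:1), CH2Cl2, 0 °C
Reagents that add atoms: none
Why: Acid hydrolysis of the isopropylidene acetal frees the diol, and the tert-butyldiphenylsilyl ether and the esters should survive brief cold acid.

Step 36
Reactants: 42 C8,C9 diol
Product: 43 C9 acetate
Conditions: Ac2O, pyridine, 4-(dimethylamino)pyridine (cat.), CH2Cl2, 25 °C
Reagents that add atoms: acetic anhydride, CC(=O)OC(C)=O
Why: Acetylation takes the secondary C9 hydroxyl, while the tertiary C8 hydroxyl beside the lactone is too hindered to react under these conditions.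

Step 37
Reactants: 43 C9 acetate
Product: 44 CNP0316115.1
Conditions: HF·pyridine, pyridine, THF, 25 °C
Reagents that add atoms: none
Why: Fluoride cleavage of the last silyl ether under weakly acidic conditions frees C16–OH without acyl migration from O4.

**Compound list**

1 | methyl (S)-3-hydroxy-2-methylpropanoate | COC(=O)[C@@H](C)CO | starting material
2 | methyl (S)-2-methyl-3-(triethylsilyloxy)propanoate | COC(=O)[C@@H](C)CO[Si](CC)(CC)CC | intermediate
3 | (S)-N-methoxy-N,2-dimethyl-3-(triethylsilyloxy)propanamide | CON(C)C(=O)[C@@H](C)CO[Si](CC)(CC)CC | intermediate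
4 | (S)-3-methyl-4-(triethylsilyloxy)butan-2-one | CC(=O)[C@@H](C)CO[Si](CC)(CC)CC | intermediate
5 | (S)-3-methyl-4-(triethylsilyloxy)but-1-en-2-yl trifluoromethanesulfonate | C=C(OS(=O)(=O)C(F)(F)F)[C@@H](C)CO[Si](CC)(CC)CC | intermediate
6 | prop-2-yn-1-ol (propargyl alcohol) | C#CCO | starting material
7 | tert-butyldiphenyl(prop-2-yn-1-yloxy)silane | C#CCO[Si](c1ccccc1)(c1ccccc1)C(C)(C)C | intermediate
8 | (Z)-tert-butyldiphenyl{[2-(tributylstannyl)-3-(trimethylsilyl)prop-2-en-1-yl]oxy}silane (Si and Sn cis) | C[Si](C)(C)/C=C(\[Sn](CCCC)(CCCC)CCCC)CO[Si](c1ccccc1)(c1ccccc1)C(C)(C)C | intermediate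
9 | (Z)-2-[(tert-butyldiphenylsilyloxy)methyl]-3-(trimethylsilyl)prop-2-enal (SiMe3 cis to CHO) | C[Si](C)(C)/C=C(\C=O)CO[Si](c1ccccc1)(c1ccccc1)C(C)(C)C | intermediate
10 | (R)-3-hydroxybutanoic acid | C[C@@H](O)CC(=O)O | starting material
11 | (R)-3-acetoxybutanoic acid | CC(=O)O[C@H](C)CC(=O)O | intermediate
12 | (S)-carvone | CC1=CC[C@@H](CC1=O)C(C)=C | starting material
13 | acetaldehyde | CC=O | starting material
14 | trans-6-(1-hydroxyethyl)carvone: hydroxyethyl on carvone C6 (briarane C1) trans to isopropenyl, both carbinol epimers | CC(O)[C@@H]1[C@@H](C(C)=C)CC=C(C)C1=O | intermediate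
15 | triethylsilyl ether of 14 | CC(O[Si](CC)(CC)CC)[C@@H]1[C@@H](C(C)=C)CC=C(C)C1=O | intermediate
16 | quaternary enone: 6-methyl-6-[1-(triethylsilyloxy)ethyl]carvone, methyl trans to isopropenyl | CC(O[Si](CC)(CC)CC)[C@@]1(C)[C@@H](C(C)=C)CC=C(C)C1=O | intermediate
17 | 11,12β-epoxy ketone: enone epoxide of 16, oxirane trans to isopropenyl | CC(O[Si](CC)(CC)CC)[C@@]1(C)[C@@H](C(C)=C)C[C@@H]2O[C@]2(C)C1=O | intermediate
18 | methoxy hydroperoxide: C14–C(CH3)(OCH3)OOH in place of isopropenyl | CC(O[Si](CC)(CC)CC)[C@@]1(C)[C@@H](C(C)(OC)OO)C[C@@H]2O[C@]2(C)C1=O | intermediate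
19 | epoxy ketone C14 acetate: 14α-OAc in place of isopropenyl, same configuration | CC(O[Si](CC)(CC)CC)[C@@]1(C)[C@@H](OC(C)=O)C[C@@H]2O[C@]2(C)C1=O | intermediate
20 | ring A allylic alcohol: C10=C11, 12β-OH trans to 14α-OAc | CC(O[Si](CC)(CC)CC)[C@@]1(C)[C@@H](OC(C)=O)C[C@H](O)C(C)=C1 | intermediate
21 | O12 tributylstannylmethyl ether of 20 | CC(O[Si](CC)(CC)CC)[C@@]1(C)[C@@H](OC(C)=O)C[C@H](OC[Sn](CCCC)(CCCC)CCCC)C(C)=C1 | intermediate
22 | ring A diol: 10β-CH2OH (cis to C15), 14α-OH, C11=C12 | CC(O[Si](CC)(CC)CC)[C@@]1(C)[C@@H](O)CC=C(C)[C@@H]1CO | intermediate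
23 | ring A hydroxy aldehyde: C9 aldehyde of 22 | CC(O[Si](CC)(CC)CC)[C@@]1(C)[C@@H](O)CC=C(C)[C@@H]1C=O | intermediate
24 | (9R) allylic alcohol: C9–OH, C8(=C7H2), C17 methyl, C19 OSiEt3 | CC(O[Si](CC)(CC)CC)[C@@]1(C)[C@@H](O)CC=C(C)[C@@H]1[C@@H](O)C(=C)[C@@H](C)CO[Si](CC)(CC)CC | intermediate
25 | tetraol: C7, C8, C9 triol (C8/C9 as in the target) and 14α-OH | CC(O[Si](CC)(CC)CC)[C@@]1(C)[C@@H](O)CC=C(C)[C@@H]1[C@@H](O)[C@@](O)(CO)[C@@H](C)CO[Si](CC)(CC)CC | intermediate
26 | C7 tert-butyldimethylsilyl ether of 25 | CC(O[Si](CC)(CC)CC)[C@@]1(C)[C@@H](O)CC=C(C)[C@@H]1[C@@H](O)[C@@](O)(CO[Si](C)(C)C(C)(C)C)[C@@H](C)CO[Si](CC)(CC)CC | intermediate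
27 | C8/C9 acetonide of 26 | CC(O[Si](CC)(CC)CC)[C@@]1(C)[C@@H](O)CC=C(C)[C@@H]1[C@H]2OC(C)(C)O[C@]2(CO[Si](C)(C)C(C)(C)C)[C@@H](C)CO[Si](CC)(CC)CC | intermediate
28 | C14 acetate of 27 | CC(O[Si](CC)(CC)CC)[C@@]1(C)[C@@H](OC(C)=O)CC=C(C)[C@@H]1[C@H]2OC(C)(C)O[C@]2(CO[Si](C)(C)C(C)(C)C)[C@@H](C)CO[Si](CC)(CC)CC | intermediate
29 | C2,C19 diol: both triethylsilyl groups removed from 28 | CC(O)[C@@]1(C)[C@@H](OC(C)=O)CC=C(C)[C@@H]1[C@H]2OC(C)(C)O[C@]2(CO[Si](C)(C)C(C)(C)C)[C@@H](C)CO | intermediate
30 | keto aldehyde: C2 methyl ketone, C19 aldehyde | CC(=O)[C@@]1(C)[C@@H](OC(C)=O)CC=C(C)[C@@H]1[C@H]2OC(C)(C)O[C@]2(CO[Si](C)(C)C(C)(C)C)[C@@H](C)C=O | intermediate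
31 | keto acid: C19 carboxylic acid | CC(=O)[C@@]1(C)[C@@H](OC(C)=O)CC=C(C)[C@@H]1[C@H]2OC(C)(C)O[C@]2(CO[Si](C)(C)C(C)(C)C)[C@@H](C)C(=O)O | intermediate
32 | keto ester: C2 methyl ketone, C19 methyl ester, 14-OAc, C8/C9 acetonide, C7 OSiMe2t-Bu | CC(=O)[C@@]1(C)[C@@H](OC(C)=O)CC=C(C)[C@@H]1[C@H]2OC(C)(C)O[C@]2(CO[Si](C)(C)C(C)(C)C)[C@@H](C)C(=O)OC | intermediate
33 | (4R) aldol adduct: C4–OH, C2 ketone, (5Z) C6–SiMe3, C16 OSiPh2t-Bu | C[Si](C)(C)/C=C(CO[Si](c1ccccc1)(c1ccccc1)C(C)(C)C)\[C@H](O)CC(=O)[C@@]2(C)[C@@H](OC(C)=O)CC=C(C)[C@@H]2[C@H]3OC(C)(C)O[C@]3(CO[Si](C)(C)C(C)(C)C)[C@@H](C)C(=O)OC | intermediate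
34 | (2R,4R) anti diol | C[Si](C)(C)/C=C(CO[Si](c1ccccc1)(c1ccccc1)C(C)(C)C)\[C@H](O)C[C@@H](O)[C@@]2(C)[C@@H](OC(C)=O)CC=C(C)[C@@H]2[C@H]3OC(C)(C)O[C@]3(CO[Si](C)(C)C(C)(C)C)[C@@H](C)C(=O)OC | intermediate
35 | C4 (R)-3-acetoxybutanoate of 34 | C[Si](C)(C)/C=C(CO[Si](c1ccccc1)(c1ccccc1)C(C)(C)C)\[C@H](OC(=O)C[C@@H](C)OC(C)=O)C[C@@H](O)[C@@]2(C)[C@@H](OC(C)=O)CC=C(C)[C@@H]2[C@H]3OC(C)(C)O[C@]3(CO[Si](C)(C)C(C)(C)C)[C@@H](C)C(=O)OC | intermediate
36 | C2 acetate of 35 | C[Si](C)(C)/C=C(CO[Si](c1ccccc1)(c1ccccc1)C(C)(C)C)\[C@H](OC(=O)C[C@@H](C)OC(C)=O)C[C@@H](OC(C)=O)[C@@]2(C)[C@@H](OC(C)=O)CC=C(C)[C@@H]2[C@H]3OC(C)(C)O[C@]3(CO[Si](C)(C)C(C)(C)C)[C@@H](C)C(=O)OC | intermediate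
37 | (5Z) C6 iodoalkene of 36 (iodine cis to C4) | I/C=C(CO[Si](c1ccccc1)(c1ccccc1)C(C)(C)C)\[C@H](OC(=O)C[C@@H](C)OC(C)=O)C[C@@H](OC(C)=O)[C@@]2(C)[C@@H](OC(C)=O)CC=C(C)[C@@H]2[C@H]3OC(C)(C)O[C@]3(CO[Si](C)(C)C(C)(C)C)[C@@H](C)C(=O)OC | intermediate
38 | C7 primary alcohol of 37 | I/C=C(CO[Si](c1ccccc1)(c1ccccc1)C(C)(C)C)\[C@H](OC(=O)C[C@@H](C)OC(C)=O)C[C@@H](OC(C)=O)[C@@]2(C)[C@@H](OC(C)=O)CC=C(C)[C@@H]2[C@H]3OC(C)(C)O[C@]3(CO)[C@@H](C)C(=O)OC | intermediate
39 | (5Z)-iodoalkene C7 aldehyde with C8/C9 acetonide and C19 methyl ester | I/C=C(CO[Si](c1ccccc1)(c1ccccc1)C(C)(C)C)\[C@H](OC(=O)C[C@@H](C)OC(C)=O)C[C@@H](OC(C)=O)[C@@]2(C)[C@@H](OC(C)=O)CC=C(C)[C@@H]2[C@H]3OC(C)(C)O[C@]3(C=O)[C@@H](C)C(=O)OC | intermediate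
40 | C7 hydroxy ester: ten-membered (7S) carbinol, C19 methyl ester, formed as its chromium alkoxide | CC(=O)O[C@H](C)CC(=O)O[C@@H]1C[C@@H](OC(C)=O)[C@@]2(C)[C@@H](OC(C)=O)CC=C(C)[C@@H]2[C@H]3OC(C)(C)O[C@@]3([C@@H](C)C(=O)OC)[C@@H](O)/C=C\1CO[Si](c4ccccc4)(c4ccccc4)C(C)(C)C | intermediate
41 | tetracyclic (7S) γ-lactone with C8/C9 acetonide, (5Z), C16 OSiPh2t-Bu | CC(=O)O[C@H](C)CC(=O)O[C@@H]1C[C@@H](OC(C)=O)[C@@]2(C)[C@@H](OC(C)=O)CC=C(C)[C@@H]2[C@H]3OC(C)(C)O[C@@]34[C@H](/C=C\1CO[Si](c5ccccc5)(c5ccccc5)C(C)(C)C)OC(=O)[C@@H]4C | intermediate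
42 | C8,C9 diol of 41 | CC(=O)O[C@H](C)CC(=O)O[C@@H]1C[C@@H](OC(C)=O)[C@@]2(C)[C@@H](OC(C)=O)CC=C(C)[C@@H]2[C@@H](O)[C@@]2(O)[C@H](/C=C\1CO[Si](c3ccccc3)(c3ccccc3)C(C)(C)C)OC(=O)[C@@H]2C | intermediate
43 | C9 acetate of 42 | CC(=O)O[C@H](C)CC(=O)O[C@@H]1C[C@@H](OC(C)=O)[C@@]2(C)[C@@H](OC(C)=O)CC=C(C)[C@@H]2[C@@H](OC(C)=O)[C@@]2(O)[C@H](/C=C\1CO[Si](c3ccccc3)(c3ccccc3)C(C)(C)C)OC(=O)[C@@H]2C | intermediate
44 | CNP0316115.1 | CC(=O)O[C@H](C)CC(=O)O[C@@H]1C[C@@H](OC(C)=O)[C@@]2(C)[C@@H](OC(C)=O)CC=C(C)[C@@H]2[C@@H](OC(C)=O)[C@@]2(O)[C@H](/C=C\1CO)OC(=O)[C@@H]2C | target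

**Step count and risks**

Total: 37 steps. Longest linear sequence: 29 steps (steps 9–37, from (S)-carvone).

Step 34. What may go wrong is poor facial selectivity in the ring-closing carbonyl addition, so that the 7R alkoxide forms, or an alkoxide that does not acylate on C19. The fallback sets out from 39 and sets C7 by reduction instead of addition. The coupling is quenched cold with aqueous NH4Cl before lactonisation, which should leave the C7 carbinol as the 7R hydroxy ester F1 (alone or mixed with 40). Dess–Martin oxidation gives the macrocyclic C7 enone F2. Corey–Bakshi–Shibata reduction with the (R)-configured 1-methyl-3,3-diphenyltetrahydropyrrolo-oxazaborole and catecholborane, in which fully substituted C8 acts as the large and alkenyl C6 as the small substituent, should give the 7S alcohol 40. Pyridinium p-toluenesulfonate in warm toluene then closes the lactone, and the route is rejoined at 41.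

Step 27. What may go wrong is low or reversed facial selectivity of the enol borinate toward the enal, which would carry through to C2. The fallback sets out from 33 as a C4 epimer mixture and sets both centres by 1,3-relationships that do not depend on the aldol. Et3SiOTf and 2,6-lutidine give the C4 silyl ether F3. Corey–Bakshi–Shibata reduction with the (S)-configured oxazaborole and catecholborane (quaternary C1 large, C3 methylene small) sets 2R in carbinol F4. Pyridinium p-toluenesulfonate in methanol at 0 °C removes the triethylsilyl group to give the 2R diol F5 as C4 epimers. MnO2 oxidises only the allylic C4 carbinol to the β-hydroxy enone F6. Me4NBH(OAc)3 then reduces the C4 ketone anti to the C2 hydroxyl, and the route is rejoined at 34.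

Step 19. What may go wrong is competing osmylation of the ring olefin, or a weak anti preference at C8. The fallback sets out from 24 and uses hydroxyl-directed oxygen transfer. VO(acac)2 with t-BuOOH should epoxidise only the allylic olefin and, for a 2-substituted allylic alcohol, erythro to the carbinol, giving the epoxy alcohol F7. KOH in aqueous DMSO opens the oxirane at primary C7 with retention at C8, and the route is rejoined at 25.

**Further compounds**

F1 | step 34 | 7R hydroxy ester (C7 epimer of 40) | CC(=O)O[C@H](C)CC(=O)O[C@@H]1C[C@@H](OC(C)=O)[C@@]2(C)[C@@H](OC(C)=O)CC=C(C)[C@@H]2[C@H]3OC(C)(C)O[C@@]3([C@@H](C)C(=O)OC)[C@H](O)/C=C\1CO[Si](c4ccccc4)(c4ccccc4)C(C)(C)C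
F2 | step 34 | macrocyclic C7 enone | CC(=O)O[C@H](C)CC(=O)O[C@@H]1C[C@@H](OC(C)=O)[C@@]2(C)[C@@H](OC(C)=O)CC=C(C)[C@@H]2[C@H]3OC(C)(C)O[C@@]3([C@@H](C)C(=O)OC)C(=O)/C=C\1CO[Si](c4ccccc4)(c4ccccc4)C(C)(C)C
F3 | step 27 | C4 triethylsilyl ether of 33 (C4 epimers) | C[Si](C)(C)/C=C(CO[Si](c1ccccc1)(c1ccccc1)C(C)(C)C)\C(O[Si](CC)(CC)CC)CC(=O)[C@@]2(C)[C@@H](OC(C)=O)CC=C(C)[C@@H]2[C@H]3OC(C)(C)O[C@]3(CO[Si](C)(C)C(C)(C)C)[C@@H](C)C(=O)OC
F4 | step 27 | 2R carbinol with C4 triethylsilyl ether (C4 epimers) | C[Si](C)(C)/C=C(CO[Si](c1ccccc1)(c1ccccc1)C(C)(C)C)\C(O[Si](CC)(CC)CC)C[C@@H](O)[C@@]2(C)[C@@H](OC(C)=O)CC=C(C)[C@@H]2[C@H]3OC(C)(C)O[C@]3(CO[Si](C)(C)C(C)(C)C)[C@@H](C)C(=O)OC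
F5 | step 27 | 2R diol (C4 epimers) | C[Si](C)(C)/C=C(CO[Si](c1ccccc1)(c1ccccc1)C(C)(C)C)\C(O)C[C@@H](O)[C@@]2(C)[C@@H](OC(C)=O)CC=C(C)[C@@H]2[C@H]3OC(C)(C)O[C@]3(CO[Si](C)(C)C(C)(C)C)[C@@H](C)C(=O)OC
F6 | step 27 | 2R β-hydroxy enone (C4 ketone) | C[Si](C)(C)/C=C(CO[Si](c1ccccc1)(c1ccccc1)C(C)(C)C)\C(=O)C[C@@H](O)[C@@]2(C)[C@@H](OC(C)=O)CC=C(C)[C@@H]2[C@H]3OC(C)(C)O[C@]3(CO[Si](C)(C)C(C)(C)C)[C@@H](C)C(=O)OC
F7 | step 19 | C7,C8 epoxy alcohol (erythro to C9–OH) | CC(O[Si](CC)(CC)CC)[C@@]1(C)[C@@H](O)CC=C(C)[C@@H]1[C@@H](O)[C@@]2(CO2)[C@@H](C)CO[Si](CC)(CC)CC
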